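**Retrosynthetic overview**
- The strategy rests on ring A (the benzoic acid ring): its C2 hydroxyl and C6 aryloxy group are meta to each other, the carbon substituent C1 lies between them, and the prenyl group at C3 is ortho to the hydroxyl. This is the substitution pattern that a vinylketene plus ynol ether benzannulation delivers.
- Ring A is therefore cut into 4-prenylcyclobut-2-en-1-one (C2 to C5 with the prenyl group) and a ring B aryl ynol ether carrying C6 (with the diaryl ether oxygen already attached) and C1 as a CH2OSi group. The diaryl ether C–O bond is made as a phenol addition to dichloroacetylene, never as an aryl–oxygen coupling.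
- The ynol ether comes from creosol (formylation, O-demethylation, regioselective MOM ether, reduction, dichlorovinyl ether, acetylide plus formaldehyde, silylation). The cyclobutenone comes from 5-methylhex-4-enoic acid (ketene plus ethoxyacetylene [2+2], reduction and transposition).
- After the benzannulation: desilylation, two-stage oxidation of the C1 CH2OH to CO2H, removal of both MOM groups.
- Ring order: ring B is bought with creosol; ring A is the only ring formed (step 12).

Key step: step 12

Remark on the chemistry: the target has no stereocentre; the four-membered-ring intermediates and the cyclohexadienone are racemic and their single stereocentre is destroyed when ring A aromatizes. ArB = 2-(methoxymethoxy)-6-[(methoxymethoxy)methyl]-4-methylphenyl; MOM = methoxymethyl; TBS = tert-butyldimethylsilyl.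

**Route**

Step 1
Reactants: 1 creosol (2-methoxy-4-methylphenol)
Product: 2 2-hydroxy-3-methoxy-5-methylbenzaldehyde
Conditions: hexamethylenetetramine, CF3CO2H, 90 °C; then H2O, 60 °C
Reagents that add atoms: hexamethylenetetramine, C1N2CN3CN1CN(C2)C3 (formyl carbon); water, O (formyl oxygen)
Why: Duff formylation, in which the iminium ion from hexamethylenetetramine attacks the only free position activated by the hydroxyl (ortho, since the para position carries the methyl group), the benzylamine is oxidized by hydride transfer to an iminium ion and water releases the aldehyde.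

Step 2
Reactants: 2 2-hydroxy-3-methoxy-5-methylbenzaldehyde
Product: 3 2,3-dihydroxy-5-methylbenzaldehyde
Conditions: BBr3, CH2Cl2, −78 °C → rt; then H2O
Reagents that add atoms: none
Why: Lewis acid O-demethylation of an aryl methyl ether (bromide attacks the methyl group of the boron-complexed ether), a standard conversion of ortho-vanillin-type aldehydes into catechol aldehydes that tolerates the formyl group.

Step 3
Reactants: 3 2,3-dihydroxy-5-methylbenzaldehyde
Product: 4 2-hydroxy-3-(methoxymethoxy)-5-methylbenzaldehyde
Conditions: NaH (2.2 equiv), DMSO, rt; then MOMCl (1.0 equiv); aq NH4Cl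
Reagents that add atoms: chloromethyl methyl ether, COCCl
Why: Regioselective Williamson-type O-alkylation of the dianion, in which the 3-phenoxide is neither conjugated to nor chelated by the formyl group and is the more nucleophilic oxygen, so one equivalent of electrophile should go to O-3 and leave the 2-OH free.

Step 4
Reactants: 4 2-hydroxy-3-(methoxymethoxy)-5-methylbenzaldehyde
Product: 5 2-(hydroxymethyl)-6-(methoxymethoxy)-4-methylphenol
Conditions: NaBH4, MeOH, 0 °C
Reagents that add atoms: none
Why: Hydride reduction of the aldehyde leaves the acetal and the phenol untouched, and doing it before the vinylation removes an ortho carbonyl group that could trap the vinyl anion formed in the next step.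

Step 5
Reactants: 5 2-(hydroxymethyl)-6-(methoxymethoxy)-4-methylphenol; 6 trichloroethylene
Product: 8 [2-[(E)-1,2-dichloroethenoxy]-3-(methoxymethoxy)-5-methylphenyl]methanol, via dichloroacetylene 7 (not isolated)
Conditions: K2CO3, DMF, 70 °C
Reagents that add atoms: none
Why: Base-mediated vinylation of a phenol with trichloroethylene, in which K2CO3 eliminates HCl from 6 to give dichloroacetylene and the phenoxide adds to it in an anti sense to give the (E)-1,2-dichlorovinyl ether, while carbonate does not deprotonate the benzylic alcohol.

Step 6
Reactants: 8 [2-[(E)-1,2-dichloroethenoxy]-3-(methoxymethoxy)-5-methylphenyl]methanol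
Product: 9 2-[(E)-1,2-dichloroethenoxy]-1-(methoxymethoxy)-3-[(methoxymethoxy)methyl]-5-methylbenzene
Conditions: MOMCl, i-Pr2NEt, CH2Cl2, 0 °C → rt
Reagents that add atoms: chloromethyl methyl ether, COCCl
Why: Methoxymethyl ether formation by alkylation of the primary alcohol with the chloromethyl ether under amine base, conditions to which the dichlorovinyl ether is inert.

Step 7
Reactants: 9 2-[(E)-1,2-dichloroethenoxy]-1-(methoxymethoxy)-3-[(methoxymethoxy)methyl]-5-methylbenzene
Product: 12 3-(ArB-oxy)prop-2-yn-1-ol, via chloroethynyl ether 10 (not isolated), via lithium aryloxyacetylide 11 (not isolated)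
Conditions: n-BuLi (2.5 equiv), THF, −78 → −40 °C; then (CH2O)n, −40 → 0 °C; aq NaHCO3
Reagents that add atoms: paraformaldehyde (as formaldehyde), C=O
Why: Dichlorovinyl ether route to ynol ethers, in which n-BuLi removes the vinyl hydrogen with loss of LiCl to give the chloroalkyne 10, chlorine–lithium exchange gives the acetylide 11 and this adds to formaldehyde (acetylide 1,2-addition), the acetals being stable to n-BuLi at low temperature.

Step 8
Reactants: 12 3-(ArB-oxy)prop-2-yn-1-ol
Product: 13 tert-butyl-[3-(ArB-oxy)prop-2-ynoxy]dimethylsilane (the ring B aryl ynol ether)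
Conditions: TBSCl, imidazole, DMF, 0 °C → rt
Reagents that add atoms: tert-butyldimethylsilyl chloride, CC(C)(C)[Si](C)(C)Cl
Why: Imidazole-promoted silylation of a primary alcohol, run in a basic medium that avoids the acid-catalysed Meyer–Schuster rearrangement to which 3-aryloxypropargyl alcohols are prone.

Step 9
Reactants: 14 5-methylhex-4-enoic acid
Product: 15 5-methylhex-4-enoyl chloride
Conditions: (COCl)2, DMF (cat.), CH2Cl2, 0 °C → rt
Reagents that add atoms: oxalyl chloride, O=C(Cl)C(=O)Cl
Why: Acid chloride formation by acyl substitution through the DMF-derived chloroiminium catalyst, mild enough to leave the trisubstituted alkene untouched.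

Step 10
Reactants: 15 5-methylhex-4-enoyl chloride; 16 ethoxyacetylene
Product: 18 3-ethoxy-4-(3-methylbut-2-enyl)cyclobut-2-en-1-one (racemic), via prenylketene 17 (not isolated)
Conditions: Et3N, 16 (3 equiv), CH2Cl2, 0 °C → rt, slow addition of 15
Reagents that add atoms: none
Why: Dehydrochlorination gives the aldoketene 17, which undergoes thermal [2+2] cycloaddition with the ynol ether, the nucleophilic unsubstituted alkyne carbon bonding to the ketene carbonyl carbon so that ethoxy ends at C3 and the prenyl group at C4; the C4 stereocentre forms without control and the product is racemic.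

Step 11
Reactants: 18 3-ethoxy-4-(3-methylbut-2-enyl)cyclobut-2-en-1-one
Product: 20 4-(3-methylbut-2-enyl)cyclobut-2-en-1-one (racemic), via cyclobutenol 19 (not isolated)
Conditions: i-Bu2AlH, Et2O, −78 °C; then 1 M HCl (aq), 0 °C
Reagents that add atoms: water, O
Why: Stork–Danheiser transposition, in which 1,2-reduction of the vinylogous ester gives the allylic alcohol 19 and its acid-induced ionization to the ethoxy-stabilized allyl cation, followed by hydrolysis, moves the carbonyl group to the former enol ether carbon; the C4 stereocentre is not touched (racemic) and the alkene cannot migrate by enolization because the enol would be a cyclobutadiene.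

Step 12
Reactants: 20 4-(3-methylbut-2-enyl)cyclobut-2-en-1-one (racemic); 13 tert-butyl-[3-(ArB-oxy)prop-2-ynoxy]dimethylsilane
Product: 25 2-[(tert-butyldimethylsilyl)oxymethyl]-3-(ArB-oxy)-6-(3-methylbut-2-enyl)phenol, via vinylketene 21 (not isolated), via vinylcyclobutenone 22 (not isolated), via dienylketene 23 (not isolated), via cyclohexadienone 24 (not isolated)
Conditions: 13 (1.0 equiv), 20 (2.0 equiv), toluene, 80 °C → 110 °C, sealed tube
Reagents that add atoms: none
Why: Danheiser benzannulation, the closest known cases being the thermal reactions of cyclobutenones with alkoxy- and siloxyalkynes: heat opens 20 by a 4π electrocyclic reaction (C4 substituent rotating outward) to the (E)-vinylketene 21, which adds [2+2] to the ynol ether 13 to give the 4-vinylcyclobutenone 22. A second, reversible 4π opening gives the dienylketene 23, and ring A is closed by its thermal disrotatory 6π electrocyclization to the cyclohexa-2,4-dienone 24, which tautomerizes to the phenol 25; in the numbering of the target the [2+2] step makes C1–C2 and C5–C6 and the 6π step re-forms C2–C3. No stereocentre is set, since the racemic centre of 20 becomes the sp3 carbon of 24 and is erased by the tautomerization. The one selectivity needed is the regiochemistry of the [2+2] step, secured by the polarization of the ynol ether: its carbon remote from oxygen is the nucleophilic one and bonds to the ketene carbonyl carbon, which places the CH2OSi carbon between the new OH and the aryloxy group and the prenyl group ortho to OH on the other side. The aryl ynol ether has no β-hydrogen for retro-ene loss on heating, its 2,6-disubstituted aryl ring is twisted so that the oxygen lone pair is left to the alkyne, and the crowded phenol of 25 should resist acylation by excess 21.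

Step 13
Reactants: 25 2-[(tert-butyldimethylsilyl)oxymethyl]-3-(ArB-oxy)-6-(3-methylbut-2-enyl)phenol
Product: 26 2-(hydroxymethyl)-3-(ArB-oxy)-6-(3-methylbut-2-enyl)phenol
Conditions: n-Bu4NF, THF, 0 °C; aq NH4Cl
Reagents that add atoms: none
Why: Fluoride cleavage of the silyl ether, driven by the Si–F bond, leaves the two methoxymethyl acetals and the alkene untouched.

Step 14
Reactants: 26 2-(hydroxymethyl)-3-(ArB-oxy)-6-(3-methylbut-2-enyl)phenol
Product: 27 2-hydroxy-6-(ArB-oxy)-3-(3-methylbut-2-enyl)benzaldehyde
Conditions: MnO2 (activated, excess), CH2Cl2, rt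
Reagents that add atoms: none
Why: Heterogeneous MnO2 oxidation is selective for benzylic alcohols and should stop at the salicylaldehyde, which is stabilized by its internal hydrogen bond, without touching the prenyl group or the protected ring B alcohol.

Step 15
Reactants: 27 2-hydroxy-6-(ArB-oxy)-3-(3-methylbut-2-enyl)benzaldehyde
Product: 28 2-hydroxy-6-(ArB-oxy)-3-(3-methylbut-2-enyl)benzoic acid
Conditions: NaClO2, NaH2PO4, 2-methyl-2-butene (excess), t-BuOH/H2O, rt
Reagents that add atoms: sodium chlorite, [Na+].[O-]Cl=O
Why: Pinnick oxidation, in which chlorous acid adds to the aldehyde and fragments to the acid while the large excess of 2-methyl-2-butene traps hypochlorous acid before it can chlorinate the prenyl alkene or the phenol rings, and the buffered pH leaves the acetals intact.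

Step 16
Reactants: 28 2-hydroxy-6-(ArB-oxy)-3-(3-methylbut-2-enyl)benzoic acid
Product: 29 2-hydroxy-6-[2-hydroxy-6-(hydroxymethyl)-4-methylphenoxy]-3-(3-methylbut-2-enyl)benzoic acid (CNP0140656.0)
Conditions: 3 M HCl (aq), MeOH, 40 °C
Reagents that add atoms: none
Why: Acid-catalysed transacetalization to methanol removes the phenolic and the benzylic methoxymethyl groups, at a temperature kept low so that the prenyl alkene, whose neighbouring phenol is tied up in a hydrogen bond to the carboxyl group, should not be protonated.

**Compound list**
1 | creosol (2-methoxy-4-methylphenol) | COc1cc(C)ccc1O | starting material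
2 | 2-hydroxy-3-methoxy-5-methylbenzaldehyde | COc1cc(C)cc(C=O)c1O | intermediate
3 | 2,3-dihydroxy-5-methylbenzaldehyde | Cc1cc(O)c(O)c(C=O)c1 | intermediate
4 | 2-hydroxy-3-(methoxymethoxy)-5-methylbenzaldehyde | COCOc1cc(C)cc(C=O)c1O | intermediate
5 | 2-(hydroxymethyl)-6-(methoxymethoxy)-4-methylphenol | COCOc1cc(C)cc(CO)c1O | intermediate
6 | trichloroethylene | ClC=C(Cl)Cl | starting material
7 | dichloroacetylene | ClC#CCl | intermediate (not isolated)
8 | [2-[(E)-1,2-dichloroethenoxy]-3-(methoxymethoxy)-5-methylphenyl]methanol | COCOc1cc(C)cc(CO)c1O/C(Cl)=C\Cl | intermediate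
9 | 2-[(E)-1,2-dichloroethenoxy]-1-(methoxymethoxy)-3-[(methoxymethoxy)methyl]-5-methylbenzene | COCOCc1cc(C)cc(OCOC)c1O/C(Cl)=C\Cl | intermediate
10 | 2-(chloroethynyloxy)-1-(methoxymethoxy)-3-[(methoxymethoxy)methyl]-5-methylbenzene | COCOCc1cc(C)cc(OCOC)c1OC#CCl | intermediate (not isolated)
11 | lithium 2-(ArB-oxy)ethynide | COCOCc1cc(C)cc(OCOC)c1OC#C[Li] | intermediate (not isolated)
12 | 3-[2-(methoxymethoxy)-6-[(methoxymethoxy)methyl]-4-methylphenoxy]prop-2-yn-1-ol | COCOCc1cc(C)cc(OCOC)c1OC#CCO | intermediate
13 | tert-butyl-[3-[2-(methoxymethoxy)-6-[(methoxymethoxy)methyl]-4-methylphenoxy]prop-2-ynoxy]dimethylsilane | COCOCc1cc(C)cc(OCOC)c1OC#CCO[Si](C)(C)C(C)(C)C | intermediate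
14 | 5-methylhex-4-enoic acid | CC(C)=CCCC(=O)O | starting material
15 | 5-methylhex-4-enoyl chloride | CC(C)=CCCC(=O)Cl | intermediate
16 | ethoxyacetylene | CCOC#C | starting material
17 | 5-methylhexa-1,4-dien-1-one (prenylketene) | CC(C)=CCC=C=O | intermediate (not isolated)
18 | 3-ethoxy-4-(3-methylbut-2-enyl)cyclobut-2-en-1-one (racemic) | CCOC1=CC(=O)C1CC=C(C)C | intermediate
19 | 3-ethoxy-4-(3-methylbut-2-enyl)cyclobut-2-en-1-ol (racemic, cis/trans mixture) | CCOC1=CC(O)C1CC=C(C)C | intermediate (not isolated)
20 | 4-(3-methylbut-2-enyl)cyclobut-2-en-1-one (racemic) | CC(C)=CCC1C=CC1=O | intermediate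
21 | (3E)-7-methylocta-1,3,6-trien-1-one | CC(C)=CC/C=C/C=C=O | intermediate (not isolated)
22 | 3-(ArB-oxy)-2-[(tert-butyldimethylsilyl)oxymethyl]-4-[(1E)-5-methylhexa-1,4-dienyl]cyclobut-2-en-1-one (racemic) | CC(C)=CC/C=C/C1C(=O)C(CO[Si](C)(C)C(C)(C)C)=C1Oc1c(OCOC)cc(C)cc1COCOC | intermediate (not isolated)
23 | (3E,5E)-3-(ArB-oxy)-2-[(tert-butyldimethylsilyl)oxymethyl]-9-methyldeca-1,3,5,8-tetraen-1-one | O=C=C(CO[Si](C)(C)C(C)(C)C)/C(Oc1c(OCOC)cc(C)cc1COCOC)=C\C=C\CC=C(C)C | intermediate (not isolated)
24 | 3-(ArB-oxy)-2-[(tert-butyldimethylsilyl)oxymethyl]-6-(3-methylbut-2-enyl)cyclohexa-2,4-dien-1-one (racemic) | O=C1C(CO[Si](C)(C)C(C)(C)C)=C(Oc2c(OCOC)cc(C)cc2COCOC)C=CC1CC=C(C)C | intermediate (not isolated)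
25 | 2-[(tert-butyldimethylsilyl)oxymethyl]-3-[2-(methoxymethoxy)-6-[(methoxymethoxy)methyl]-4-methylphenoxy]-6-(3-methylbut-2-enyl)phenol | CC(C)=CCc1ccc(Oc2c(OCOC)cc(C)cc2COCOC)c(CO[Si](C)(C)C(C)(C)C)c1O | intermediate
26 | 2-(hydroxymethyl)-3-[2-(methoxymethoxy)-6-[(methoxymethoxy)methyl]-4-methylphenoxy]-6-(3-methylbut-2-enyl)phenol | CC(C)=CCc1ccc(Oc2c(OCOC)cc(C)cc2COCOC)c(CO)c1O | intermediate
27 | 2-hydroxy-6-[2-(methoxymethoxy)-6-[(methoxymethoxy)methyl]-4-methylphenoxy]-3-(3-methylbut-2-enyl)benzaldehyde | CC(C)=CCc1ccc(Oc2c(OCOC)cc(C)cc2COCOC)c(C=O)c1O | intermediate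
28 | 2-hydroxy-6-[2-(methoxymethoxy)-6-[(methoxymethoxy)methyl]-4-methylphenoxy]-3-(3-methylbut-2-enyl)benzoic acid | CC(C)=CCc1ccc(Oc2c(OCOC)cc(C)cc2COCOC)c(C(=O)O)c1O | intermediate
29 | 2-hydroxy-6-[2-hydroxy-6-(hydroxymethyl)-4-methylphenoxy]-3-(3-methylbut-2-enyl)benzoic acid | CC(C)=CCc1ccc(Oc2c(O)cc(C)cc2CO)c(C(=O)O)c1O | target

**Step count**
Total step count: 16. Longest linear sequence: 13 steps (steps 1–8, then 12–16); the cyclobutenone branch (steps 9–11) joins at step 12.

**Steps most likely to fail**

1. Step 12. The aryl ynol ether is a weaker ketene acceptor than alkyl or silyl ynol ethers. At the temperature needed to open the cyclobutenone, the vinylketene may be lost to dimerization and the cyclobutenone to polymerization faster than the [2+2] capture occurs, or the adduct may stall before its second ring opening. The fallback sets out from 13 and comes back at 25; it generates the same vinylketene photochemically at room temperature. Commercial 4-methylpent-3-en-1-ol is oxidized (PhI(OAc)2, TEMPO cat., CH2Cl2) to 4-methylpent-3-enal F1, which is used at once in a Wittig reaction with 1-(triphenylphosphoranylidene)propan-2-one to give (3E)-7-methylocta-3,6-dien-2-one F2. Kinetic enolization (LiN(SiMe3)2, THF, −78 °C) and acylation with 2,2,2-trifluoroethyl trifluoroacetate give (5E)-1,1,1-trifluoro-9-methyldeca-5,8-diene-2,4-dione F3, and detrifluoroacetylative diazo transfer (MsN3, Et3N, H2O, MeCN) gives (3E)-1-diazo-7-methylocta-3,6-dien-2-one F4. Irradiation of F4 with 13 (medium-pressure mercury lamp, Pyrex, CH2Cl2, rt) should trigger a photochemical Wolff rearrangement to 21 at low stationary concentration; brief warming (toluene, 80 °C) should carry 22–24 through to 25.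

2. Step 11. The strained, volatile enone may be lost during the acidic transposition and isolation (polymerization, addition of water), and dehydration through the β-hydroxy ketone may place the double bond on the substituted side. The fallback sets out from 15 and comes back at 25 (through 21); it avoids any four-membered-ring precursor. Reduction of 15 (LiAlH(Ot-Bu)3, THF, −78 °C) gives 5-methylhex-4-enal F5. Horner–Wadsworth–Emmons olefination (triethyl phosphonoacetate, NaH, THF) gives ethyl (2E)-7-methylocta-2,6-dienoate F6, saponification (LiOH, THF/H2O) gives (2E)-7-methylocta-2,6-dienoic acid F7, and (COCl)2 with DMF (cat.) gives (2E)-7-methylocta-2,6-dienoyl chloride F8. Slow addition of F8 to Et3N and 13 in toluene at 80 °C should effect 1,4-dehydrochlorination (γ-deprotonation of the acylammonium ion) to the vinylketene 21 in the presence of the ynol ether, which then enters the same cascade to 25.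

3. Step 16. Under protic acid the prenyl alkene may be protonated and captured by the neighbouring phenol or by methanol, and the ring B benzylic alcohol may be solvolysed, before the less labile benzylic acetal is fully cleaved. The fallback sets out from 28 and comes back at 29 and makes no new isolable compound (F0). It replaces protic acid by silyl triflate activation in a basic medium: Me3SiOTf and 2,2'-bipyridyl (CH2Cl2, 0 °C) should convert both acetals into silyl and pyridinium species, and addition of water should then release the phenol and the alcohol at neutral pH with no free acid in contact with the alkene.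

**Further compounds**
F1 | step 12 | 4-methylpent-3-enal | CC(C)=CCC=O
F2 | step 12 | (3E)-7-methylocta-3,6-dien-2-one | CC(C)=CC/C=C/C(C)=O
F3 | step 12 | (5E)-1,1,1-trifluoro-9-methyldeca-5,8-diene-2,4-dione | CC(C)=CC/C=C/C(=O)CC(=O)C(F)(F)F
F4 | step 12 | (3E)-1-diazo-7-methylocta-3,6-dien-2-one | CC(C)=CC/C=C/C(=O)C=[N+]=[N-]
F5 | step 11 | 5-methylhex-4-enal | CC(C)=CCCC=O
F6 | step 11 | ethyl (2E)-7-methylocta-2,6-dienoate | CCOC(=O)/C=C/CCC=C(C)C
F7 | step 11 | (2E)-7-methylocta-2,6-dienoic acid | CC(C)=CCC/C=C/C(=O)O
F8 | step 11 | (2E)-7-methylocta-2,6-dienoyl chloride | CC(C)=CCC/C=C/C(=O)Cl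
F0 | step 16 | none | none
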